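**Retrosynthetic overview**
1. Feature: ring B is a 1,2,3,4-tetrasubstituted benzene. C1′ (bond to C2 of ring C) and C2′ (prenyl) are adjacent carbon-bearing positions, C3′/C4′ are adjacent oxygen-bearing positions, and C5′/C6′ are adjacent CH positions. This pattern corresponds to a disubstituted alkyne (C1′, C2′) added across C2/C5 of a 3-alkoxyfuran (C3′ to C6′), with the furan ring oxygen ending up on C3′.
2. Ring C is cut at O1–C2 (cyclodehydration) and C2–C3 (enolate acylation). This gives 3,4-bis(MOM-oxy)-2-prenylbenzoic acid and a fully MOM-protected, omega-oxygenated phloroacetophenone.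
3. The ketone comes from phloroglucinol tris-MOM ether by directed lithiation and acylation with the Weinreb amide of MOM-protected glycolic acid. Ring A is purchased.
4. The acid comes from methyl 3-hydroxy-4-methoxy-2-prenylbenzoate by MOM protection, thiolate demethylation and reprotection. That benzoate comes from 3-methoxyfuran and methyl 6-methylhept-5-en-2-ynoate by Diels–Alder addition and bridge opening, and the ynoate comes from methyl propiolate and prenyl bromide.
5. Ring order: ring B is built in step 2, ring A is bought, and ring C is closed last in step 11.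

Key step: step 2

Remark: the target has no stereocentre and its side-chain alkene carries two methyl groups, so no configuration has to be set; the stereocentres that appear in three intermediates are transient and racemic.

Step 1
Reactants: 1 methyl propiolate; 2 prenyl bromide (1-bromo-3-methylbut-2-ene)
Product: 3 methyl 6-methylhept-5-en-2-ynoate
Conditions: CuI (10 mol %), Bu4NBr (10 mol %), K2CO3 (1.5 equiv), DMF, 0 °C to rt
Reagents that add atoms: none
Why: Copper-catalysed coupling of a terminal alkyne with an allylic halide, in which the copper acetylide formed from the acidic propiolate C–H under carbonate displaces bromide at the unhindered primary carbon of 2 (direct rather than allylically transposed substitution, since the other terminus is fully substituted), while the weak base at or below room temperature should leave the doubly activated C4 methylene of the skipped enynoate unisomerised.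

Step 2
Reactants: 3 methyl 6-methylhept-5-en-2-ynoate; 4 3-methoxyfuran
Product: 6 methyl 3-hydroxy-4-methoxy-2-(3-methylbut-2-en-1-yl)benzoate, via oxanorbornadiene adduct 5 (not isolated)
Conditions: 3, Me2AlCl (1.2 equiv), CH2Cl2, −78 °C; then 4 (2.5 equiv), −78 °C to 0 °C; aq. potassium sodium tartrate
Reagents that add atoms: none
Why: Me2AlCl binds the ester carbonyl of 3 and lowers the alkyne LUMO, so the electron-rich diene 4 adds in a concerted but strongly asynchronous [4+2] cycloaddition in which furan C2, the nucleophilic terminus of the C2=C3 enol ether, bonds to the ynoate beta-carbon carrying the prenyl CH2 (C3′–C2′) ahead of the bond from furan C5 to the alpha-carbon (C6′–C1′). Ring B is thus closed as a six-membered carbocycle by an intermolecular Diels–Alder reaction that makes both sigma bonds at once, first as the oxygen-bridged bicycle 5, whose two bridgehead stereocentres are locked to each other by the bridge, arise as a racemate and disappear on aromatisation, so nothing has to control them. The aluminium Lewis acid then ionises the C6′–O bond of the bridge, because only this cation is conjugated through C5′=C4′ with the methoxy oxygen, whereas a cation at C3′ would be cross-conjugated to OMe and would place charge next to the ester-bearing carbon; loss of the C3′ proton gives the arene with the former bridge oxygen as the C3′ hydroxyl between OMe and prenyl. The closest known reaction type is the Lewis-acid-promoted Diels–Alder reaction of furans and alkoxyfurans with alkynoates, followed by isomerisation of the 7-oxanorbornadienes to phenols. The step needs regioselectivity twice (orientation of addition and direction of opening), and both follow from the single donor on furan C3, which gives the para relationship of OMe and CO2Me expected of a diene with an inner donor group. It also needs chemoselectivity for the furan over the prenyl alkene as partner of the activated ynoate, secured by the far higher nucleophilicity and the excess of 4, and it needs the absence of protic acid, secured because the Al–CH3 bonds take up the released proton as methane and the new oxygen stays on aluminium until the tartrate quench, so the C3′ oxygen cannot add to the prenyl alkene.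

Step 3
Reactants: 6 methyl 3-hydroxy-4-methoxy-2-(3-methylbut-2-en-1-yl)benzoate
Product: 7 methyl 4-methoxy-3-(methoxymethoxy)-2-(3-methylbut-2-en-1-yl)benzoate
Conditions: NaH (1.2 equiv), MOMCl (1.3 equiv), DMF, 0 °C to rt
Reagents that add atoms: chloromethyl methyl ether (MOMCl), COCCl
Why: Williamson-type O-alkylation (MOM ether formation) of the only acidic site, which masks the flanked C3 phenol as a base-stable acetal so that step 4 has to expel a single aryloxide para to the carboxyl group instead of a catecholate next to an existing phenoxide.

Step 4
Reactants: 7 methyl 4-methoxy-3-(methoxymethoxy)-2-(3-methylbut-2-en-1-yl)benzoate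
Product: 8 4-hydroxy-3-(methoxymethoxy)-2-(3-methylbut-2-en-1-yl)benzoic acid
Conditions: NaSEt (6 equiv), DMF, 120 °C, argon; then 1 M HCl to pH 4, 0 °C
Reagents that add atoms: none
Why: Nucleophilic (SN2) demethylation by a soft thiolate, in which ethanethiolate attacks the methyl carbon of the C4 ether, whose aryloxide leaving group is stabilised by the para carboxyl function, and equally the methyl carbon of the hindered ester (alkyl–oxygen cleavage, indifferent to the ortho prenyl group), while the MOM acetal and the trisubstituted alkene are inert to a non-acidic, weakly basic nucleophile.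

Step 5
Reactants: 8 4-hydroxy-3-(methoxymethoxy)-2-(3-methylbut-2-en-1-yl)benzoic acid
Product: 10 3,4-bis(methoxymethoxy)-2-(3-methylbut-2-en-1-yl)benzoic acid, via MOM ester 9 (not isolated)
Conditions: MOMCl (2.5 equiv), iPr2NEt (3 equiv), CH2Cl2, 0 °C to rt; concentrate; LiOH (3 equiv), THF/H2O, rt; 1 M HCl to pH 4, 0 °C
Reagents that add atoms: chloromethyl methyl ether (MOMCl), COCCl; lithium hydroxide, [Li+].[OH-]
Why: Double O-alkylation with MOMCl followed by saponification, in which phenol and carboxylate are both alkylated and the acylal-type ester 9 is then hydrolysed by hydroxide at room temperature far faster than an ordinary ortho-substituted benzoate, the aryl MOM ethers being stable to base.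

Step 6
Reactants: 11 phloroglucinol
Product: 12 1,3,5-tris(methoxymethoxy)benzene
Conditions: NaH (3.6 equiv), MOMCl (3.6 equiv), DMF, 0 °C to rt
Reagents that add atoms: chloromethyl methyl ether (MOMCl), COCCl
Why: Threefold Williamson-type O-alkylation, in which the hard, oxocarbenium-like electrophile reacts at oxygen and not at the ring carbons of the phloroglucinol anion, and the three acetals later serve as directing groups for lithiation.

Step 7
Reactants: 13 methyl glycolate
Product: 14 methyl 2-(methoxymethoxy)acetate
Conditions: MOMCl (1.3 equiv), iPr2NEt (1.5 equiv), CH2Cl2, 0 °C to rt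
Reagents that add atoms: chloromethyl methyl ether (MOMCl), COCCl
Why: MOM ether formation on a primary alcohol under amine base, conditions that leave the methyl ester untouched.

Step 8
Reactants: 14 methyl 2-(methoxymethoxy)acetate
Product: 15 N-methoxy-2-(methoxymethoxy)-N-methylacetamide
Conditions: MeNH(OMe)·HCl (1.5 equiv), iPrMgCl (3 equiv), THF, −20 °C to 0 °C; aq. NH4Cl
Reagents that add atoms: N,O-dimethylhydroxylamine hydrochloride, CNOC.Cl
Why: Weinreb amide synthesis by aminolysis of the ester with the chloromagnesium amide made in the flask from the amine hydrochloride and iPrMgCl, a nucleophile reactive enough below 0 °C to spare the acetal.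

Step 9
Reactants: 12 1,3,5-tris(methoxymethoxy)benzene; 15 N-methoxy-2-(methoxymethoxy)-N-methylacetamide
Product: 17 2-(methoxymethoxy)-1-[2,4,6-tris(methoxymethoxy)phenyl]ethan-1-one, via aryllithium 16 (not isolated)
Conditions: 12, n-BuLi (1.1 equiv), THF, 0 °C, 1 h; then 15, −78 °C to 0 °C; aq. NH4Cl
Reagents that add atoms: none
Why: Directed ortho-metalation followed by the Weinreb ketone synthesis, in which every ring C–H of 12 lies between two coordinating OMOM groups and all three are equivalent, so a single aryllithium forms, and the chelated tetrahedral adduct with 15 holds until the quench, which rules out a second addition.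

Step 10
Reactants: 10 3,4-bis(methoxymethoxy)-2-(3-methylbut-2-en-1-yl)benzoic acid; 17 2-(methoxymethoxy)-1-[2,4,6-tris(methoxymethoxy)phenyl]ethan-1-one
Product: 20 1-[3,4-bis(methoxymethoxy)-2-(3-methylbut-2-en-1-yl)phenyl]-2-(methoxymethoxy)-3-[2,4,6-tris(methoxymethoxy)phenyl]propane-1,3-dione (racemic at C2), via acyl imidazolide 18 (not isolated), via lithium enolate 19 (not isolated)
Conditions: flask A: 10, CDI (1.1 equiv), THF, rt; flask B: 17 (1.1 equiv), LiN(SiMe3)2 (3.2 equiv), THF, −78 °C; A into B, −78 °C to 0 °C; aq. NH4Cl
Reagents that add atoms: none
Why: Crossed Claisen-type C-acylation of a preformed lithium enolate by an acyl imidazolide, in which only 17 has an enolisable position alpha to a carbonyl, the imidazolide favours C- over O-acylation, three equivalents of base cover the ketone, the imidazole released by CDI and the acidic 1,3-diketone product, and the new C2 stereocentre forms without control as a labile racemate that is erased in step 11.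

Step 11
Reactants: 20 1-[3,4-bis(methoxymethoxy)-2-(3-methylbut-2-en-1-yl)phenyl]-2-(methoxymethoxy)-3-[2,4,6-tris(methoxymethoxy)phenyl]propane-1,3-dione
Product: 22 2-[3,4-dihydroxy-2-(3-methylbut-2-en-1-yl)phenyl]-3,5,7-trihydroxy-4H-chromen-4-one (CNP0210655.0), via free hexahydroxy diketone 21 (not isolated)
Conditions: HCl (1.25 M in MeOH), 40 °C, argon
Reagents that add atoms: none
Why: Acid-catalysed acetal exchange with methanol followed by cyclodehydration, as in the closing stage of a Baker–Venkataraman flavone synthesis, in which either of the two equivalent ortho hydroxyls of ring A, once freed, adds to the ring-B ketone (6-exo-trig), loss of water gives the aromatic pyranone ring C with the C3 hydroxyl in place, and the low acid strength and temperature are chosen because MOM cleavage is much faster than protonation of the trisubstituted alkene next to the C3′ hydroxyl.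

**Compound list**
1 | methyl propiolate | C#CC(=O)OC | starting material
2 | prenyl bromide (1-bromo-3-methylbut-2-ene) | CC(C)=CCBr | starting material
3 | methyl 6-methylhept-5-en-2-ynoate | COC(=O)C#CCC=C(C)C | intermediate
4 | 3-methoxyfuran | COc1ccoc1 | starting material
5 | methyl 5-methoxy-3-(3-methylbut-2-en-1-yl)-7-oxabicyclo[2.2.1]hepta-2,5-diene-2-carboxylate (racemate, one enantiomer drawn; formed in the flask) | COC(=O)C1=C(CC=C(C)C)[C@@H]2O[C@H]1C=C2OC | intermediate
6 | methyl 3-hydroxy-4-methoxy-2-(3-methylbut-2-en-1-yl)benzoate | COC(=O)c1ccc(OC)c(O)c1CC=C(C)C | intermediate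
7 | methyl 4-methoxy-3-(methoxymethoxy)-2-(3-methylbut-2-en-1-yl)benzoate | COC(=O)c1ccc(OC)c(OCOC)c1CC=C(C)C | intermediate
8 | 4-hydroxy-3-(methoxymethoxy)-2-(3-methylbut-2-en-1-yl)benzoic acid | OC(=O)c1ccc(O)c(OCOC)c1CC=C(C)C | intermediate
9 | methoxymethyl 3,4-bis(methoxymethoxy)-2-(3-methylbut-2-en-1-yl)benzoate (formed in the flask) | COCOC(=O)c1ccc(OCOC)c(OCOC)c1CC=C(C)C | intermediate
10 | 3,4-bis(methoxymethoxy)-2-(3-methylbut-2-en-1-yl)benzoic acid | OC(=O)c1ccc(OCOC)c(OCOC)c1CC=C(C)C | intermediate
11 | phloroglucinol | Oc1cc(O)cc(O)c1 | starting material
12 | 1,3,5-tris(methoxymethoxy)benzene | COCOc1cc(OCOC)cc(OCOC)c1 | intermediate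
13 | methyl glycolate | COC(=O)CO | starting material
14 | methyl 2-(methoxymethoxy)acetate | COCOCC(=O)OC | intermediate
15 | N-methoxy-2-(methoxymethoxy)-N-methylacetamide | COCOCC(=O)N(C)OC | intermediate
16 | [2,4,6-tris(methoxymethoxy)phenyl]lithium (formed in the flask) | [Li]c1c(OCOC)cc(OCOC)cc1OCOC | intermediate
17 | 2-(methoxymethoxy)-1-[2,4,6-tris(methoxymethoxy)phenyl]ethan-1-one | COCOCC(=O)c1c(OCOC)cc(OCOC)cc1OCOC | intermediate
18 | 1-[3,4-bis(methoxymethoxy)-2-(3-methylbut-2-en-1-yl)benzoyl]-1H-imidazole (formed in the flask) | O=C(n1ccnc1)c1ccc(OCOC)c(OCOC)c1CC=C(C)C | intermediate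
19 | lithium (Z)-2-(methoxymethoxy)-1-[2,4,6-tris(methoxymethoxy)phenyl]ethen-1-olate (chelated enolate; formed in the flask) | [Li]O/C(=C\OCOC)c1c(OCOC)cc(OCOC)cc1OCOC | intermediate
20 | 1-[3,4-bis(methoxymethoxy)-2-(3-methylbut-2-en-1-yl)phenyl]-2-(methoxymethoxy)-3-[2,4,6-tris(methoxymethoxy)phenyl]propane-1,3-dione (racemic and enolisable at C2) | COCOC(C(=O)c1c(OCOC)cc(OCOC)cc1OCOC)C(=O)c1ccc(OCOC)c(OCOC)c1CC=C(C)C | intermediate
21 | 1-[3,4-dihydroxy-2-(3-methylbut-2-en-1-yl)phenyl]-2-hydroxy-3-(2,4,6-trihydroxyphenyl)propane-1,3-dione (racemic and enolisable at C2; formed in the flask) | OC(C(=O)c1c(O)cc(O)cc1O)C(=O)c1ccc(O)c(O)c1CC=C(C)C | intermediate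
22 | 2-[3,4-dihydroxy-2-(3-methylbut-2-en-1-yl)phenyl]-3,5,7-trihydroxy-4H-chromen-4-one (CNP0210655.0) | CC(C)=CCc1c(-c2oc3cc(O)cc(O)c3c(=O)c2O)ccc(O)c1O | target

**Step count**
Total: 11 steps. Longest linear sequence: 7 steps (1, 2, 3, 4, 5, 10, 11).

**Steps most likely to fail**

Step 2. The beta-alkyl ynoate may add too slowly. Lewis-acid-induced oligomerisation of the furan could then overtake closure of the second bond, as could proton loss after the first C–C bond, which amounts to simple conjugate alkenylation at furan C2. The fallback keeps the furan-to-benzene construction of ring B but uses a halogen as placeholder for the prenyl group. It sets out from 1 and 4 and rejoins the route at 7. Bromination of the alkyne terminus of 1 (NBS, AgNO3 cat., acetone, rt) gives methyl 3-bromopropiolate F1, a much stronger dienophile that needs no Lewis acid. Warming F1 with 4 in toluene should give racemic methyl 3-bromo-5-methoxy-7-oxabicyclo[2.2.1]hepta-2,5-diene-2-carboxylate F2, with the same orientation (furan C2 to the bromine-bearing carbon). A trace of p-TsOH, harmless while no prenyl group is present, opens F2 to methyl 2-bromo-3-hydroxy-4-methoxybenzoate F3. MOM protection as in step 3 gives methyl 2-bromo-4-methoxy-3-(methoxymethoxy)benzoate F4. A Stille coupling of F4 with tributyl(3-methylbut-2-en-1-yl)stannane (Pd(PPh3)4, DMF, 100 °C) then places the prenyl group on C2 and delivers 7.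

Step 11. Six acetals have to be removed and ring C closed in one acid treatment. That exposure may be long enough for the prenyl alkene to be protonated and captured by the neighbouring C3′ hydroxyl (closure to a chroman) or by methanol. The fallback separates the two tasks so that no strong protic acid is present at any point. It sets out from 20 and rejoins the route at 22 by way of 21, which is now isolated. Thiol-assisted Lewis-acid acetal transfer (ZnBr2, n-PrSH, CH2Cl2, 0 °C, short contact) moves the six methoxymethyl groups onto sulfur and frees 21. Ring C is then closed under buffered conditions (NaOAc, AcOH, 80 °C), the classical weak-acid cyclodehydration of ortho-hydroxy 1,3-diketones, to give 22. No compound outside the list is made (F0).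

Step 10. The intermolecular acylation may fail in three ways: O-acylation of the enolate, sluggish attack on the electron-rich ortho-substituted acyl donor, or competing deprotonation of the benzylic-allylic CH2 of the donor by the excess amide base. The fallback makes the acyl transfer intramolecular and uses a weaker base. It sets out from 17 and 10 and rejoins the route at 22, through 21 under the conditions of step 11. One of the two equivalent MOM ethers ortho to the ketone of 17 is cleaved selectively (I2 cat., MeOH, rt; assisted by the neighbouring carbonyl) to give 1-[2-hydroxy-4,6-bis(methoxymethoxy)phenyl]-2-(methoxymethoxy)ethan-1-one F5. Steglich-type esterification of F5 with 10 (EDC, DMAP, CH2Cl2) gives 3,5-bis(methoxymethoxy)-2-[(methoxymethoxy)acetyl]phenyl 3,4-bis(methoxymethoxy)-2-(3-methylbut-2-en-1-yl)benzoate F6. Baker–Venkataraman rearrangement of F6 (KOH, pyridine, 50 °C) moves the aroyl group to the alpha-carbon through a six-membered transition state. The product is 1-[3,4-bis(methoxymethoxy)-2-(3-methylbut-2-en-1-yl)phenyl]-3-[2-hydroxy-4,6-bis(methoxymethoxy)phenyl]-2-(methoxymethoxy)propane-1,3-dione F7, which is deprotected and cyclised exactly as 20.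

**Further compounds**
F1 | step 2 | methyl 3-bromopropiolate | COC(=O)C#CBr
F2 | step 2 | methyl 3-bromo-5-methoxy-7-oxabicyclo[2.2.1]hepta-2,5-diene-2-carboxylate (racemate, one enantiomer drawn) | COC(=O)C1=C(Br)[C@@H]2O[C@H]1C=C2OC
F3 | step 2 | methyl 2-bromo-3-hydroxy-4-methoxybenzoate | COC(=O)c1ccc(OC)c(O)c1Br
F4 | step 2 | methyl 2-bromo-4-methoxy-3-(methoxymethoxy)benzoate | COC(=O)c1ccc(OC)c(OCOC)c1Br
F0 | step 11 | none | none
F5 | step 10 | 1-[2-hydroxy-4,6-bis(methoxymethoxy)phenyl]-2-(methoxymethoxy)ethan-1-one | COCOCC(=O)c1c(O)cc(OCOC)cc1OCOC
F6 | step 10 | 3,5-bis(methoxymethoxy)-2-[(methoxymethoxy)acetyl]phenyl 3,4-bis(methoxymethoxy)-2-(3-methylbut-2-en-1-yl)benzoate | COCOCC(=O)c1c(OC(=O)c2ccc(OCOC)c(OCOC)c2CC=C(C)C)cc(OCOC)cc1OCOC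
F7 | step 10 | 1-[3,4-bis(methoxymethoxy)-2-(3-methylbut-2-en-1-yl)phenyl]-3-[2-hydroxy-4,6-bis(methoxymethoxy)phenyl]-2-(methoxymethoxy)propane-1,3-dione (racemic at C2) | COCOC(C(=O)c1c(O)cc(OCOC)cc1OCOC)C(=O)c1ccc(OCOC)c(OCOC)c1CC=C(C)C
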